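**Strategy.** The six-membered carbocycle of the chromanone (C4a, C5, C6, C7, C8, C8a) is a dearomatised phloroglucinol: oxygenated C5, C7 and C8a alternate with carbon-substituted C6, C8 and C4a, the pattern of a folded 3,5-dioxo ester. The ring is therefore assembled de novo. In one pot, the extended enolate of the 6-methyl group of an enantiopure dihydropyranone ester is acylated by a pinene-derived cyclobutylpropanoate, and the new ketone's α′-carbanion (future C6) then attacks the neighbouring ester carbon (future C5). This Claisen closure forges C5–C6 and aromatises. The phenylpropanoic arm (C8) and the prenyl group (quaternary C6) follow.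

Key step: step 10

Remark 1: chromanone numbering (O1, C2, C3, C4, C4a, C5–C8, C8a) is used for the core; the target is drawn as its 5-hydroxy-7-oxo tautomer, to which the product of step 14 is expected to settle.
Remark 2: in step 14 whichever enantiomer of the Trost ligand delivers the drawn C6 configuration is taken.

Step 1
Reactants: 1 (1S,5S)-(−)-α-pinene
Product: 2 2-[(1R,3R)-3-acetyl-2,2-dimethylcyclobutyl]acetic acid (cis-pinonic acid)
Conditions: RuCl3·xH2O (2 mol %), NaIO4 (4.1 equiv), MeCN/EtOAc/H2O, 0 °C → rt
Reagents that add atoms: sodium periodate [Na+].[O-]I(=O)(=O)=O; water O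
Why: Ruthenium tetroxide generated in situ (Sharpless oxidative cleavage) cuts the trisubstituted alkene to methyl ketone and acid; both cyclobutane stereocentres come unchanged from the pinene as the cis pair.

Step 2
Reactants: 2 2-[(1R,3R)-3-acetyl-2,2-dimethylcyclobutyl]acetic acid
Product: 4 1-diazo-3-[(1R,3R)-3-acetyl-2,2-dimethylcyclobutyl]propan-2-one, via acid chloride 3 (not isolated)
Conditions: (COCl)2, DMF (cat.), CH2Cl2, 0 °C → rt; then Me3SiCHN2 (2.2 equiv), THF/MeCN, 0 °C
Reagents that add atoms: trimethylsilyldiazomethane C[Si](C)(C)C=[N+]=[N-]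
Why: First half of an Arndt–Eistert homologation, in which the acid chloride acylates the diazo carbon to give the α-diazoketone while the methyl ketone is inert.

Step 3
Reactants: 4 1-diazo-3-[(1R,3R)-3-acetyl-2,2-dimethylcyclobutyl]propan-2-one
Product: 6 methyl 3-[(1S,3R)-3-acetyl-2,2-dimethylcyclobutyl]propanoate, via ketene 5 (not isolated)
Conditions: AgO2CPh (10 mol %), Et3N, MeOH, rt, dark
Reagents that add atoms: methanol CO
Why: Silver-catalysed Wolff rearrangement gives the ketene, which methanol traps as the one-carbon-homologated ester; the migrating CH2 is not stereogenic and the ring centres are not involved.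

Step 4
Reactants: 6 methyl 3-[(1S,3R)-3-acetyl-2,2-dimethylcyclobutyl]propanoate
Product: 7 methyl 3-[(1S,3S)-2,2-dimethyl-3-(prop-1-en-2-yl)cyclobutyl]propanoate
Conditions: Zn, CH2Br2, TiCl4, THF/CH2Cl2, 0 °C → rt
Reagents that add atoms: dibromomethane BrCBr
Why: Takai–Lombardo methylenation is non-basic, so the ketone becomes the isopropenyl group without epimerising the adjacent ring CH and without touching the ester.

Step 5
Reactants: 8 methyl (3R)-3-hydroxybutanoate
Product: 9 methyl (2R,3R)-3-hydroxy-2-methylbutanoate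
Conditions: LiN(iPr)2 (2.2 equiv), THF, −78 → −20 °C; MeI, DMPU, −78 → 0 °C
Reagents that add atoms: iodomethane CI
Why: Fráter–Seebach alkylation, in which the chelated alkoxide–enolate dianion is methylated on the face away from the C3 methyl and should give mainly the anti (2R,3R) ester.

Step 6
Reactants: 9 methyl (2R,3R)-3-hydroxy-2-methylbutanoate
Product: 10 methyl (2R,3R)-3-[(tert-butyldimethylsilyl)oxy]-2-methylbutanoate
Conditions: TBSCl, imidazole, DMF, rt
Reagents that add atoms: tert-butyldimethylsilyl chloride CC(C)(C)[Si](C)(C)Cl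
Why: Standard silylation masks the alcohol for the acylation in step 8.

Step 7
Reactants: 10 methyl (2R,3R)-3-[(tert-butyldimethylsilyl)oxy]-2-methylbutanoate
Product: 11 (2R,3R)-3-[(tert-butyldimethylsilyl)oxy]-2-methylbutanoic acid
Conditions: LiOH, THF/MeOH/H2O, 0 °C → rt; 1 M HCl to pH 3 at 0 °C
Reagents that add atoms: water O
Why: Mild saponification, under which the hindered α-centre is not expected to epimerise and β-elimination of the silyloxy group should be slow.

Step 8
Reactants: 11 (2R,3R)-3-[(tert-butyldimethylsilyl)oxy]-2-methylbutanoic acid; 12 methyl acetoacetate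
Product: 14 methyl (4R,5R)-2-acetyl-5-[(tert-butyldimethylsilyl)oxy]-4-methyl-3-oxohexanoate (C2 unassigned; enol mixture), via acid chloride 13 (not isolated)
Conditions: 1-chloro-N,N,2-trimethylprop-1-en-1-amine, CH2Cl2, 0 °C; then 12, MgCl2, pyridine, CH2Cl2, 0 °C → rt
Reagents that add atoms: none
Why: Ghosez's reagent makes the acid chloride under neutral conditions that spare the silyl ether, and the magnesium enolate of the β-keto ester is C-acylated (Rathke–Cowan conditions) to the triacylmethane.

Step 9
Reactants: 14 methyl (4R,5R)-2-acetyl-5-[(tert-butyldimethylsilyl)oxy]-4-methyl-3-oxohexanoate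
Product: 15 methyl (2R,3R)-2,3,6-trimethyl-4-oxo-3,4-dihydro-2H-pyran-5-carboxylate
Conditions: HF (48 % aq.), MeCN, 0 °C → rt
Reagents that add atoms: none
Why: Desilylation frees the hydroxyl, which adds to the more electrophilic acetyl carbonyl (6-exo-trig hemiketal) and dehydrates to the vinylogous ester; the carbinol C–O bond is never broken, so C2 keeps its configuration and the anti acid maps onto the trans-2,3-dimethyl ring.

Step 10
Reactants: 15 methyl (2R,3R)-2,3,6-trimethyl-4-oxo-3,4-dihydro-2H-pyran-5-carboxylate; 7 methyl 3-[(1S,3S)-2,2-dimethyl-3-(prop-1-en-2-yl)cyclobutyl]propanoate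
Product: 17 (2R,3R)-6-{[(1R,3S)-2,2-dimethyl-3-(prop-1-en-2-yl)cyclobutyl]methyl}-5,7-dihydroxy-2,3-dimethyl-2,3-dihydro-4H-chromen-4-one, via keto ester 16 (not isolated)
Conditions: 15 (2.1 equiv), LiN(iPr)2 (2.0 equiv), THF, −78 → −40 °C; 7 (1.0 equiv), −78 → −20 °C; then LiN(iPr)2 (2.5 equiv), −78 → 0 °C; AcOH quench (excess 15 recovered)
Reagents that add atoms: none
Why: The 6-methyl group of 15 is the γ-position of a doubly activated vinylogous ester, so a slight deficit of amide base gives the thermodynamic extended enolate, which undergoes Claisen acylation at its terminal carbon (future C8) with ester 7 to give keto ester 16, held as its C8-centred enolate. A second charge of LiN(iPr)2 then removes a proton from the CH2 between the ketone and the cyclobutylmethyl group (future C6), and this terminal carbanion of the 1,3-dianion attacks the C5 ester in a 6-(enolendo)-exo-trig Dieckmann–Claisen closure; loss of methoxide and enolisation give the phloroglucinol, which makes the closure irreversible. The closest known reactions are the Harris-type Claisen cyclisation of 3,5-dioxoalkanoate polyanions to phloroglucinols and the toluate-anion acylation–cyclisation route to 1,3-naphthalenediols. One ring (the carbocycle) is closed and no stereocentre is created, because C6 becomes an aromatic carbon; C2 and C3 of the pyranone are spectators. The step needs γ- over α′-deprotonation and C- over O-cyclisation: the first is secured by enolate equilibration and the hindered tertiary C3–H, the second by the cis disposition of ester and side chain on the ring double bond, the higher nucleophilicity of the dianion terminus and the aromatic sink. Low temperature and only a small excess of base limit retro-oxa-Michael opening of the pyranone.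

Step 11
Reactants: 17 (2R,3R)-6-{[(1R,3S)-2,2-dimethyl-3-(prop-1-en-2-yl)cyclobutyl]methyl}-5,7-dihydroxy-2,3-dimethyl-2,3-dihydro-4H-chromen-4-one; 18 (E)-cinnamaldehyde
Product: 19 (2R,3R,10S)-6-{[(1R,3S)-2,2-dimethyl-3-(prop-1-en-2-yl)cyclobutyl]methyl}-5,8-dihydroxy-2,3-dimethyl-10-phenyl-2,3,9,10-tetrahydro-4H,8H-pyrano[2,3-f]chromen-4-one (lactol bridging O7 and C8 of the chromanone; anomers)
Conditions: (S)-2-[diphenyl(trimethylsilyloxy)methyl]pyrrolidine (20 mol %), PhCO2H (20 mol %), toluene, 0 °C → rt
Reagents that add atoms: none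
Why: Iminium-catalysed Friedel–Crafts alkylation of the only free aromatic position (C8) followed by hemiacetalisation with the 7-OH; the silyloxydiphenylmethyl group of the (S)-catalyst shields the Re face of the β-carbon, so C8 should add to the Si face, which corresponds to the (S) benzylic centre.

Step 12
Reactants: 19 the lactol of step 11
Product: 20 (2R,3R,10S)-6-{[(1R,3S)-2,2-dimethyl-3-(prop-1-en-2-yl)cyclobutyl]methyl}-5-hydroxy-2,3-dimethyl-10-phenyl-2,3,9,10-tetrahydro-4H,8H-pyrano[2,3-f]chromene-4,8-dione
Conditions: Ag2CO3 on Celite (5 equiv), toluene, 80 °C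
Reagents that add atoms: none
Why: Fétizon oxidation converts the lactol into the lactone under neutral conditions that should leave the chelated phenol, the alkene and the cyclobutane alone.

Step 13
Reactants: 20 the lactone of step 12
Product: 21 (3S)-3-[(2R,3R)-6-{[(1R,3S)-2,2-dimethyl-3-(prop-1-en-2-yl)cyclobutyl]methyl}-5,7-dihydroxy-2,3-dimethyl-4-oxo-3,4-dihydro-2H-chromen-8-yl]-3-phenylpropanoic acid
Conditions: LiOH (4 equiv), THF/H2O, 0 °C; 1 M HCl to pH 3–4 at 0 °C
Reagents that add atoms: water O
Why: Saponification of the aryl ester (dihydrocoumarin) is fast, the cold, mildly acidic work-up avoids relactonisation and protonation of the isopropenyl group, and any cis isomer at C3 formed earlier should return to the more stable trans ring under base.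

Step 14
Reactants: 21 the acid of step 13; 22 3-methylbut-2-en-1-yl acetate (prenyl acetate)
Product: 23 (3S)-3-[(2R,3R,6R)-6-{[(1R,3S)-2,2-dimethyl-3-(prop-1-en-2-yl)cyclobutyl]methyl}-5-hydroxy-2,3-dimethyl-6-(3-methylbut-2-en-1-yl)-4,7-dioxo-3,4,6,7-tetrahydro-2H-chromen-8-yl]-3-phenylpropanoic acid
Conditions: Pd2(dba)3·CHCl3 (2.5 mol %), N,N′-(trans-cyclohexane-1,2-diyl)bis[2-(diphenylphosphanyl)benzamide] (DACH-phenyl Trost ligand, 7.5 mol %, the enantiomer that furnishes 23), Cs2CO3 (2.2 equiv), degassed THF, 0 °C → rt; pH 4 buffer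
Reagents that add atoms: none
Why: Tsuji–Trost dearomative C-allylation, in which the 7-phenoxide attacks the π-prenyl complex formed from zerovalent palladium through C6 (ortho to both oxygens and less hindered than C8) at the less substituted allyl terminus, O-prenyl products re-ionise, and the chiral pocket of the Trost ligand is relied on to select the C6 face that gives the (6R) centre.

**Compound list**

1 | (1S,5S)-(−)-α-pinene | CC1=CC[C@H]2C[C@@H]1C2(C)C | starting material
2 | 2-[(1R,3R)-3-acetyl-2,2-dimethylcyclobutyl]acetic acid | CC(=O)[C@@H]1C[C@H](CC(=O)O)C1(C)C | intermediate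
3 | 2-[(1R,3R)-3-acetyl-2,2-dimethylcyclobutyl]acetyl chloride | CC(=O)[C@@H]1C[C@H](CC(Cl)=O)C1(C)C | intermediate
4 | 1-diazo-3-[(1R,3R)-3-acetyl-2,2-dimethylcyclobutyl]propan-2-one | CC(=O)[C@@H]1C[C@H](CC(=O)C=[N+]=[N-])C1(C)C | intermediate
5 | 3-[(1S,3R)-3-acetyl-2,2-dimethylcyclobutyl]prop-1-en-1-one (ketene) | CC(=O)[C@@H]1C[C@H](CC=C=O)C1(C)C | intermediate
6 | methyl 3-[(1S,3R)-3-acetyl-2,2-dimethylcyclobutyl]propanoate | CC(=O)[C@@H]1C[C@H](CCC(=O)OC)C1(C)C | intermediate
7 | methyl 3-[(1S,3S)-2,2-dimethyl-3-(prop-1-en-2-yl)cyclobutyl]propanoate | C=C(C)[C@@H]1C[C@H](CCC(=O)OC)C1(C)C | intermediate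
8 | methyl (3R)-3-hydroxybutanoate | C[C@@H](O)CC(=O)OC | starting material
9 | methyl (2R,3R)-3-hydroxy-2-methylbutanoate | C[C@@H](O)[C@@H](C)C(=O)OC | intermediate
10 | methyl (2R,3R)-3-[(tert-butyldimethylsilyl)oxy]-2-methylbutanoate | CC(C)(C)[Si](C)(C)O[C@H](C)[C@@H](C)C(=O)OC | intermediate
11 | (2R,3R)-3-[(tert-butyldimethylsilyl)oxy]-2-methylbutanoic acid | CC(C)(C)[Si](C)(C)O[C@H](C)[C@@H](C)C(=O)O | intermediate
12 | methyl acetoacetate | CC(=O)CC(=O)OC | starting material
13 | (2R,3R)-3-[(tert-butyldimethylsilyl)oxy]-2-methylbutanoyl chloride | CC(C)(C)[Si](C)(C)O[C@H](C)[C@@H](C)C(Cl)=O | intermediate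
14 | methyl (4R,5R)-2-acetyl-5-[(tert-butyldimethylsilyl)oxy]-4-methyl-3-oxohexanoate | CC(C)(C)[Si](C)(C)O[C@H](C)[C@@H](C)C(=O)C(C(C)=O)C(=O)OC | intermediate
15 | methyl (2R,3R)-2,3,6-trimethyl-4-oxo-3,4-dihydro-2H-pyran-5-carboxylate | C[C@H]1OC(C)=C(C(=O)OC)C(=O)[C@@H]1C | intermediate
16 | methyl (2R,3R)-6-{4-[(1S,3S)-2,2-dimethyl-3-(prop-1-en-2-yl)cyclobutyl]-2-oxobutyl}-2,3-dimethyl-4-oxo-3,4-dihydro-2H-pyran-5-carboxylate | C=C(C)[C@@H]1C[C@H](CCC(=O)CC2=C(C(=O)OC)C(=O)[C@H](C)[C@@H](C)O2)C1(C)C | intermediate
17 | (2R,3R)-6-{[(1R,3S)-2,2-dimethyl-3-(prop-1-en-2-yl)cyclobutyl]methyl}-5,7-dihydroxy-2,3-dimethyl-2,3-dihydro-4H-chromen-4-one | C=C(C)[C@@H]1C[C@H](Cc2c(O)cc3O[C@H](C)[C@@H](C)C(=O)c3c2O)C1(C)C | intermediate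
18 | (E)-cinnamaldehyde | O=C/C=C/c1ccccc1 | starting material
19 | (2R,3R,10S)-6-{[(1R,3S)-2,2-dimethyl-3-(prop-1-en-2-yl)cyclobutyl]methyl}-5,8-dihydroxy-2,3-dimethyl-10-phenyl-2,3,9,10-tetrahydro-4H,8H-pyrano[2,3-f]chromen-4-one | C=C(C)[C@@H]1C[C@H](Cc2c3OC(O)C[C@@H](c4ccccc4)c3c3O[C@H](C)[C@@H](C)C(=O)c3c2O)C1(C)C | intermediate
20 | (2R,3R,10S)-6-{[(1R,3S)-2,2-dimethyl-3-(prop-1-en-2-yl)cyclobutyl]methyl}-5-hydroxy-2,3-dimethyl-10-phenyl-2,3,9,10-tetrahydro-4H,8H-pyrano[2,3-f]chromene-4,8-dione | C=C(C)[C@@H]1C[C@H](Cc2c3OC(=O)C[C@@H](c4ccccc4)c3c3O[C@H](C)[C@@H](C)C(=O)c3c2O)C1(C)C | intermediate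
21 | (3S)-3-[(2R,3R)-6-{[(1R,3S)-2,2-dimethyl-3-(prop-1-en-2-yl)cyclobutyl]methyl}-5,7-dihydroxy-2,3-dimethyl-4-oxo-3,4-dihydro-2H-chromen-8-yl]-3-phenylpropanoic acid | C=C(C)[C@@H]1C[C@H](Cc2c(O)c([C@@H](CC(=O)O)c3ccccc3)c3O[C@H](C)[C@@H](C)C(=O)c3c2O)C1(C)C | intermediate
22 | 3-methylbut-2-en-1-yl acetate | CC(C)=CCOC(C)=O | starting material
23 | (3S)-3-[(2R,3R,6R)-6-{[(1R,3S)-2,2-dimethyl-3-(prop-1-en-2-yl)cyclobutyl]methyl}-5-hydroxy-2,3-dimethyl-6-(3-methylbut-2-en-1-yl)-4,7-dioxo-3,4,6,7-tetrahydro-2H-chromen-8-yl]-3-phenylpropanoic acid | C=C(C)[C@@H]1C[C@H](C[C@@]2(CC=C(C)C)C(=O)C([C@@H](CC(=O)O)c3ccccc3)=C3O[C@H](C)[C@@H](C)C(=O)C3=C2O)C1(C)C | target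

**Step count.** Total: 14 steps. Longest linear sequence: 10 steps (steps 5–14, from 8). The cyclobutane branch (steps 1–4) joins at step 10.

**Steps most likely to fail**

Step 14. The catalyst may not discriminate the two faces of C6, whose substituents differ only far from the ring, and O-prenylation or attack at the tertiary allyl terminus may compete. The fallback gives up catalyst control in favour of separation. It sets out from acid 21, which is treated with prenyl bromide in aqueous KOH at 0 °C (classical alkylative dearomatisation of an acylphloroglucinol). This should give 23 together with its C6 epimer, (3S)-3-[(2R,3R,6S)-…]-3-phenylpropanoic acid F1. The two are diastereomers and would be separated by preparative HPLC, so the fallback rejoins the route at 23.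

Step 10. Excess amide base may deprotonate C3 of the pyranone (epimerisation or retro-oxa-Michael ring opening), the first Claisen acylation with a simple ester may be sluggish, and the ketone enolate oxygen may close onto the C5 ester to give a pyranone instead of the carbocycle. The fallback splits the annulation into two controlled operations. It sets out from ester 7, which is converted with MeNHOMe·HCl and iPrMgCl into the Weinreb amide N-methoxy-N-methyl-3-[(1S,3S)-2,2-dimethyl-3-(prop-1-en-2-yl)cyclobutyl]propanamide F2. F2 is added to the extended enolate from one equivalent of 15 (LiN(iPr)2, 1.05 equiv, −78 °C); the stable chelate prevents proton exchange, so keto ester 16 is isolated after work-up. Keto ester 16 is then cyclised under thermodynamic control with NaH in THF at 0 °C → rt, which rejoins the route at 17.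

Step 11. Condensation at the aldehyde carbon (1,2-addition leading to a 2-phenylchromene) may compete with conjugate addition, and facial control by the amine catalyst may be insufficient on this hindered acylphloroglucinol. The fallback sets the benzylic centre at the acyl-azolium oxidation level instead. It sets out from 17, which is combined with 18, a chiral triazolium carbene precatalyst, a mild base and a quinone oxidant (oxidative carbene-catalysed annulation of enals with phenols). This should give lactone 20 directly, where the fallback rejoins the route; it creates no compound outside the list (entry F0).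

**Further compounds**

F1 | step 14 | (3S)-3-[(2R,3R,6S)-6-{[(1R,3S)-2,2-dimethyl-3-(prop-1-en-2-yl)cyclobutyl]methyl}-5-hydroxy-2,3-dimethyl-6-(3-methylbut-2-en-1-yl)-4,7-dioxo-3,4,6,7-tetrahydro-2H-chromen-8-yl]-3-phenylpropanoic acid | C=C(C)[C@@H]1C[C@H](C[C@]2(CC=C(C)C)C(=O)C([C@@H](CC(=O)O)c3ccccc3)=C3O[C@H](C)[C@@H](C)C(=O)C3=C2O)C1(C)C
F2 | step 10 | N-methoxy-N-methyl-3-[(1S,3S)-2,2-dimethyl-3-(prop-1-en-2-yl)cyclobutyl]propanamide | C=C(C)[C@@H]1C[C@H](CCC(=O)N(C)OC)C1(C)C
F0 | step 11 | none | none
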